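## Structural features

The target is a C20 diterpenoid acetate. Numbering used here: C15 is the acetoxy carbon; ring A is C15–C1=C2(CH3)–C3(=O)–C4; C5 is the exocyclic alkene CH on C4; the oxolane is C6(CH3)–C7–C8–C9–O; C10 is the CMe2 carbon; C11, C12 and C13 (CHCH3) lead to the C14 ketone on C15. Ring A is a cross-conjugated cyclopentenone fused through C15 and the exocyclic C4=C5 bond to a twelve-membered carbocycle (C4, C5–C14, C15), which the oxolane oxygen bridges between C6 and C9. C5 and C10 are trans on the oxolane, and the C4=C5 alkene is E, so the oxolane lies on the C15 side and not on the C3 carbonyl side. There are four stereocentres: C15 (quaternary, S) and C13 (R) flank the C14 ketone, and C6 (quaternary ether, S) and C9 (S) sit 1,4 across the oxolane; the two pairs are remote from each other. The fragile groups are the tertiary, doubly allylic α-keto acetate, the dienone (conjugate addition, light, E/Z lability) and the epimerisable C13. The real difficulty is the fully substituted C15 carbinol of defined absolute configuration between two trigonal ring carbons and a ketone, followed by closure of a strained ansa ring with control of C6 and C13. The key step uses the fact that C15, with its oxygen, its exocyclic carbonyl carbon C14 and its two ring neighbours C1 and C4, is C1 of (−)-quinic acid with hydroxyl, carboxyl and two ring CH2 groups, while the oxygens on quinic C3 and C4 become the handles at C2 and C3; an atom-by-atom check shows that the S configuration at C15 results only when the trans-diol bond (quinic C4–C5) is cleaved and the ring is re-closed from quinic C6 onto quinic C4.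

## Logic of the disconnections

27 ⇒ 26. Cut: the O15–acyl bond. The acetate is the most labile group (a leaving group β to nothing only once C4 is trigonal), so it is put on last. This leaves a free tertiary alcohol that tolerates organomagnesium, palladium and radical chemistry. The forward step must acylate a hindered tertiary hydroxyl without touching C13.

26 ⇒ 25. Cut: C11–C12, with the hydrogen on C13. This opens the twelve-membered ring to a neopentyl bromide (no β-hydrogen, inert to ionic reagents) and an isopropenyl ketone, and removes the C13 stereocentre. The forward step must let a 12-endo radical conjugate addition outrun simple reduction, must deliver hydrogen to the correct face at C13, and can only work from the E alkene.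

25 ⇒ 24 ⇒ 23. Cut: C2–CH3. The methyl group is traded for the oxygen that the cyclohexane precursor already carries at this carbon, through the enol triflate of a 1,2-dione. The forward steps need sulfonylation of the acidic enol only, and a palladium-catalysed methylation that ignores the alkyl bromide and both enones.

23 ⇒ 22 ⇒ 21 ⇒ 20. Cut: C13–C14 (acyl–vinyl bond), with C2/C3 returned to the diol level. The vinyl nucleophile has to meet an acyl donor at C14 while no ketone is present, so C3 is held as a carbinol in 20 and both ring oxygens are oxidised afterwards. Demands: addition to an amide next to a quaternary alkoxide, and a double oxidation that does not cleave the diol.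

20 ⇒ 19 ⇒ 9 + 18. Cut: C5–C6. This divides the skeleton into two halves of similar size and makes C6 a tertiary α-oxy radical (from an acid) that substitutes iodine on a β-iodo enone. C6 need not be controlled in 18, but the forward step must add anti to the C9 substituent and give the E alkene. The C3 ketone that activates C5 is then masked by reduction (19 ⇒ 20).

9 ⇒ 8 ⇒ 7. Functional-group changes only: C5–I from the enol of a 2-formyl ketone, and the C3 ketone from the aldol carbinol. Both aldol stereocentres vanish, so 7 may be a mixture.

7 ⇒ 6 ⇒ 5. Cut: C3–C4; reconnect C3–C5. This is the strategic retron: a 2-formylcyclopentanol is a ring-contracted cyclohexane-1,2-diol. It turns ring A into a cyclohexane whose stereocentres are all of chiral-pool origin. The forward step needs chemoselective cleavage of one diol and one donor/acceptor pairing in the aldol.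

5 ⇒ 4 ⇒ 3 ⇒ 2 ⇒ 1. Protecting-group logic on the cyclohexane: the trans-4,5-diol is masked as a diacetal while the 3-hydroxyl is silylated, then released. C14 is carried from 4 onwards as an N-methoxy-N-methylamide and not as an ester. The amide cannot lactonise onto the C3 hydroxyls that appear in 7 and 20, and it is already the acyl donor needed for 20 ⇒ 21.

18 ⇒ 17 ⇒ 16 ⇒ 15 ⇒ 14 ⇒ 10 + 11. Cut: C6–O (epoxide opening), then the oxidation level at the carboxyl carbon, then the C9–H bond (reagent-controlled ketone reduction sets C9), then C8–C9 (acylation). The forward sequence needs only one controlled centre (C9), because C6 is re-set in the coupling.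

## Other disconnections considered

Alternative 1: Both C–O bonds of ring A (C15–O and C3–O) are cut, leading to the macrocyclic acylfulvene A1. In the forward sense, sensitised photooxygenation adds singlet oxygen across C15 and C3 to give the endoperoxide A2, and an amine base removes H3 with O–O cleavage (Kornblum–DeLaMare) to give the hydroxy dienone A3, which is the same compound as 26. In its favour: both oxygens arrive in one operation at the very end, ring A needs no protecting groups, and the peroxide can only open one way because C15 has no hydrogen. Against it here: the C15 configuration would come from the facial selectivity of a cycloaddition onto an ansa-fulvene, governed only by the conformation of the bridge. An acyl-substituted fulvene is a poor partner for electrophilic oxygen and its peroxide has several rearrangement channels. A1 itself (a reactive fulvene inside a strained ring, with C13 next to a fulvene-conjugated ketone) is harder to reach than 25. Comparison: on structure the chosen plan fixes C15 from the chiral pool, whereas this route creates it last under substrate control. On mechanism a pericyclic step replaces an ionic aldol. On step economy after the macrocycle this alternative is the better one, and it ends at the same penultimate compound.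

Alternative 2: The C6 methyl carbon (C17) is reconnected to C11 as a ketone bridge, and C6–C17 and C9–C10 are cut, leading to the furan A4 and the dibromo ketone A5. In the forward sense, the oxyallyl cation released from A5 by Fe2(CO)9 adds across the furan in a [4+3] cycloaddition to give the oxabicycle A6. In its favour: the oxolane, the quaternary C6 and the C6/C9 relationship (methyl cis to C10, hence C5 trans to C10) are set by the bicyclic constraint in one step from simple materials. On this point it is better than the chosen plan, which relies on steric approach control at C6. Against it: A6 is formed racemic unless an absolute control element is added; the unsymmetrical cation can add in two orientations; and the bridge must later be cut at C11–C17 next to a quaternary carbon, with C7=C8 reduced. It also solves only the oxolane half: ring A and C15 would still be needed and could still come from the chosen key step. Comparison: equal or better on relative configuration, worse on absolute configuration, and no gain in step count against the four steps to 18.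

Alternative 3: C4–C15 is cut and C15 and C3 are tied through oxygen as a furan, leading to the furanophane carbinol A7. In the forward sense, Dy(OTf)3 in wet acetonitrile ionises the C4 carbinol, water adds at C15, the furan opens and a conrotatory 4π closure gives the hydroxycyclopentenone A8, contracting the macrocycle and forming ring A at once (Piancatelli rearrangement). In its favour: one catalytic step builds ring A, the C15 carbinol and the carbocycle, and a furan is a robust linchpin for assembling the large ring; in bond economy at ring A this is better than the chosen plan. Against it: a furan substituted at the carbon that must accept water is the difficult case of this rearrangement. The C15 configuration would depend on the torquoselectivity of the closure under remote control, since C4 becomes trigonal later. The product still needs C4–C5 dehydrogenation and oxidation at C14 in a molecule with several enolisable sites. Comparison: shorter on paper, but the chosen plan is safer for the absolute configuration at C15 and for the oxidation pattern.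

Key step: step 5

Remark on the chemistry: centres that later become trigonal or radical (C3/C4 of 7, C3 of 20–22, ring C2 of 16–18) are carried as epimer mixtures and are left undefined in the SMILES.

## Route

Step 1
Reactants: 1 (−)-quinic acid
Product: 2 methyl 4,5-O-[(2S,3S)-2,3-dimethoxybutane-2,3-diyl]quinate
Conditions: butane-2,3-dione, HC(OMe)3, CSA (cat.), MeOH, reflux
Reagents that add atoms: butane-2,3-dione CC(=O)C(C)=O; methanol CO; trimethyl orthoformate COC(OC)OC (methoxy source and water scavenger)
Why: Fischer esterification and thermodynamic bis-ketalisation in one pot; only the trans-diequatorial 4,5-diol can span a chair 1,4-dioxane with both methoxy groups axial (anomeric effect), so the 1- and 3-hydroxyls stay free.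

Step 2
Reactants: 2 methyl 4,5-O-[(2S,3S)-2,3-dimethoxybutane-2,3-diyl]quinate
Product: 3 methyl 3-O-(tert-butyldimethylsilyl)-4,5-O-[(2S,3S)-2,3-dimethoxybutane-2,3-diyl]quinate
Conditions: TBSCl, imidazole, DMAP (cat.), DMF, 40 °C
Reagents that add atoms: tert-butyldimethylsilyl chloride CC(C)(C)[Si](C)(C)Cl
Why: Silylation of the secondary 3-hydroxyl; the tertiary α-hydroxy ester hydroxyl is too hindered for the silyl chloride.

Step 3
Reactants: 3 methyl 3-O-(tert-butyldimethylsilyl)-4,5-O-[(2S,3S)-2,3-dimethoxybutane-2,3-diyl]quinate
Product: 4 N-methoxy-N-methyl-3-O-(tert-butyldimethylsilyl)-4,5-O-[(2S,3S)-2,3-dimethoxybutane-2,3-diyl]quinamide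
Conditions: MeNH(OMe)·HCl, iPrMgCl, THF, −20 → 0 °C
Reagents that add atoms: N,O-dimethylhydroxylamine hydrochloride CNOC.Cl
Why: Aminolysis of the ester by the magnesium amide formed in the flask (Weinreb amide formation); the α-alkoxide assists, and silyl ether and diacetal are inert to the base.

Step 4
Reactants: 4 N-methoxy-N-methyl-3-O-(tert-butyldimethylsilyl)-4,5-O-[(2S,3S)-2,3-dimethoxybutane-2,3-diyl]quinamide
Product: 5 N-methoxy-N-methyl-3-O-(tert-butyldimethylsilyl)quinamide (free trans-4,5-diol; quinic acid numbering)
Conditions: TFA/H2O (9:1), 0 °C, short contact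
Reagents that add atoms: none
Why: Acid hydrolysis of the bis-ketal; the hindered secondary silyl ether and the amide should survive brief cold aqueous acid.

Step 5
Reactants: 5 N-methoxy-N-methyl-3-O-(tert-butyldimethylsilyl)quinamide
Product: 7 (2R,15S)-2-(tert-butyldimethylsilyloxy)-3,15-dihydroxy-4-formyl-N-methoxy-N-methylcyclopentane-15-carboxamide (target numbering; C3/C4 epimers), via ring-opened dialdehyde 6 (not isolated)
Conditions: NaIO4, THF/H2O, 0 °C; extractive work-up; then pyrrolidine (30 mol %), CH2Cl2, −20 → 0 °C
Reagents that add atoms: none
Why: Periodate forms a cyclic ester with the only free vicinal diol and fragments it to dialdehyde 6, in which the α-silyloxy aldehyde (future C3) is reversibly masked as a five-membered lactol by the C15 hydroxyl. Pyrrolidine condenses with the unhindered CH2-flanked aldehyde (C5) to give an enamine whose α-carbon C4 adds to the C3 aldehyde, and hydrolysis of the iminium ion returns the amine (intramolecular enamine aldol, Hajos–Parrish-type aminocatalysis, here as a six-to-five ring contraction of a cleaved cyclohexanediol). The ring closes in a 5-(enolexo)-exo-trig mode and the only new skeletal bond is C3–C4. C3 and C4 become stereocentres (the trans aldol is expected from the closed transition state), but neither needs control because both are trigonal after steps 6 and 7, while C15 and C2 are spectators that keep the configuration of quinic C1 and C3. The step needs one donor/acceptor pairing: the α-branched, α-oxygenated aldehyde forms an enamine slowly, is the more electrophilic carbonyl and is tied up as the lactol, so closure in the reverse sense (C2 onto C5) is disfavoured. It must also stop at the aldol stage, which is why no acid co-catalyst is used and the temperature stays at or below 0 °C. The amide in place of an ester keeps the new C3 hydroxyl from lactonising onto C14.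

Step 6
Reactants: 7 (2R,15S)-2-(tert-butyldimethylsilyloxy)-3,15-dihydroxy-4-formyl-N-methoxy-N-methylcyclopentane-15-carboxamide
Product: 8 (2R,15S)-2-(tert-butyldimethylsilyloxy)-15-hydroxy-4-[(Z)-hydroxymethylene]-N-methoxy-N-methyl-3-oxocyclopentane-15-carboxamide
Conditions: IBX (1.5 equiv), DMSO, rt
Reagents that add atoms: none
Why: Hypervalent-iodine oxidation of the secondary aldol carbinol (β-hydroxy aldehyde to β-keto aldehyde); the product is the hydrogen-bonded hydroxymethylene ketone, which erases both aldol stereocentres, and the tertiary alcohol is inert.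

Step 7
Reactants: 8 (2R,15S)-2-(tert-butyldimethylsilyloxy)-15-hydroxy-4-[(Z)-hydroxymethylene]-N-methoxy-N-methyl-3-oxocyclopentane-15-carboxamide
Product: 9 (2R,15S)-2-(tert-butyldimethylsilyloxy)-15-hydroxy-4-[(E)-iodomethylene]-N-methoxy-N-methyl-3-oxocyclopentane-15-carboxamide
Conditions: Ph3P, I2, Et3N, MeCN, 0 °C → rt
Reagents that add atoms: iodine II
Why: The enol oxygen is activated as an oxyphosphonium ion and displaced by iodide at the less hindered formyl-derived carbon C5 by addition–elimination (β-dicarbonyl enol to β-iodo enone); iodine anti to the carbonyl is expected, and the geometry is erased in step 12 in any case.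

Step 8
Reactants: 10 3-bromo-2,2-dimethylpropanoic acid, 11 4-bromo-2-methylbut-1-ene
Product: 14 1-bromo-2,2,6-trimethylhept-6-en-3-one, via 3-bromo-2,2-dimethylpropanoyl chloride 12 (not isolated), via (3-methylbut-3-en-1-yl)magnesium bromide 13 (not isolated)
Conditions: 10: (COCl)2, DMF (cat.), CH2Cl2, rt, evaporate; 11: Mg, THF, 40 °C; combine with CuI (5 mol %), THF, −78 → −20 °C
Reagents that add atoms: none
Why: Copper-catalysed acylation of a Grignard reagent by an acid chloride stops at the ketone because the acyl group is neopentyl-type; the bromide sits on a carbon whose neighbour is quaternary, so neither elimination nor displacement can occur.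

Step 9
Reactants: 14 1-bromo-2,2,6-trimethylhept-6-en-3-one
Product: 15 (3S)-1-bromo-2,2,6-trimethylhept-6-en-3-ol
Conditions: (R)-2-methyl-CBS-oxazaborolidine (20 mol %), catecholborane, toluene, −40 → 0 °C
Reagents that add atoms: none
Why: CBS reduction: the oxazaborolidine distinguishes the tert-alkyl from the primary alkyl group, and the (R)-catalyst should give the 3S carbinol (the future C9); catecholborane is used as the hydride source so that the 1,1-disubstituted alkene is not hydroborated.

Step 10
Reactants: 15 (3S)-1-bromo-2,2,6-trimethylhept-6-en-3-ol
Product: 17 [(5S)-5-(1-bromo-2-methylpropan-2-yl)-2-methyloxolan-2-yl]methanol (C2 epimers), via hydroxy epoxide 16 (not isolated)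
Conditions: mCPBA, CH2Cl2, 0 °C; then CSA (cat.), rt
Reagents that add atoms: 3-chloroperoxybenzoic acid O=C(OO)c1cccc(Cl)c1
Why: Prilezhaev epoxidation of the electron-rich alkene, then acid-catalysed 5-exo opening of the epoxide at its tertiary carbon by the carbinol oxygen, so the C9–O bond is never broken. The new quaternary centre forms unselectively, which does not matter because it becomes a radical in step 12.

Step 11
Reactants: 17 [(5S)-5-(1-bromo-2-methylpropan-2-yl)-2-methyloxolan-2-yl]methanol
Product: 18 (5S)-5-(1-bromo-2-methylpropan-2-yl)-2-methyloxolane-2-carboxylic acid (C2 epimers)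
Conditions: TEMPO (cat.), PhI(OAc)2, MeCN/H2O (1:1), rt
Reagents that add atoms: water O
Why: Oxoammonium oxidation of the primary alcohol to the aldehyde and, through its hydrate, to the acid; the ether and the neopentyl bromide are inert.

Step 12
Reactants: 9 (2R,15S)-2-(tert-butyldimethylsilyloxy)-15-hydroxy-4-[(E)-iodomethylene]-N-methoxy-N-methyl-3-oxocyclopentane-15-carboxamide, 18 (5S)-5-(1-bromo-2-methylpropan-2-yl)-2-methyloxolane-2-carboxylic acid
Product: 19 (2R,4E,6S,9S,15S)-coupled enone: amide and OH on C15, OTBS on C2, C3 ketone, C4=C5, C5 bonded to C6 of the 2,5-trans oxolane carrying C10(CH3)2–C11H2Br on C9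
Conditions: [Ir(dF(CF3)ppy)2(dtbbpy)]PF6 (2 mol %), K2HPO4, DMSO, blue LEDs, rt, degassed
Reagents that add atoms: none
Why: The photoexcited iridium complex oxidises the carboxylate of 18; loss of CO2 gives the tertiary α-oxy C6 radical, which adds to C5 of the β-iodo enone, and the α-keto radical expels an iodine atom that closes the photoredox cycle as iodide (decarboxylative radical addition–β-elimination, the vinylic substitution known for β-sulfonyl and β-halo acceptors). The planar C6 radical should be attacked anti to the bulky C9 substituent, which puts C5 trans to C10 (6S). The E alkene should be preferred, because the 15-hydroxyl can hydrogen-bond to the oxolane oxygen while the Z isomer presses that oxygen against the C3 carbonyl, and the two isomers can equilibrate under the sensitising conditions.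

Step 13
Reactants: 19 coupled enone
Product: 20 (2R,4Z,6S,9S,15S)-allylic alcohol: as 19 with C3 reduced to CH(OH) (C3 epimers)
Conditions: NaBH4, CeCl3·7H2O, MeOH, −78 °C
Reagents that add atoms: none
Why: Luche reduction gives clean 1,2-reduction of the enone and leaves amide, bromide and silyl ether untouched; the C3 carbinol is a temporary mask whose configuration is irrelevant, and it removes the only ketone before the organomagnesium step.

Step 14
Reactants: 20 allylic alcohol
Product: 21 (2R,4Z,6S,9S,15S)-isopropenyl ketone: as 20 with C14 as C(=O)–C(CH3)=CH2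
Conditions: isopropenylmagnesium bromide (5 equiv), THF, −20 °C → rt; aq. NH4Cl
Reagents that add atoms: isopropenylmagnesium bromide CC(=C)[Mg]Br
Why: Weinreb ketone synthesis: the excess reagent first deprotonates the two hydroxyls and then adds to the amide to give a chelated tetrahedral intermediate that collapses to the enone only on work-up. With C3 at the alcohol level there is no competing ketone, and the neopentyl bromide is inert.

Step 15
Reactants: 21 isopropenyl ketone
Product: 22 (2R,4Z,6S,9S,15S)-triol: as 21 with free 2-OH
Conditions: HF·pyridine, pyridine, THF, 0 °C → rt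
Reagents that add atoms: none
Why: Fluoride-assisted cleavage of the secondary silyl ether under buffered conditions that spare the allylic alcohol, the enone and the bromide.

Step 16
Reactants: 22 triol
Product: 23 (4E,6S,9S,15S)-diosphenol: ring A = 2,15-dihydroxycyclopent-1-en-3-one with exocyclic C4=C5, isopropenyl ketone on C15
Conditions: IBX (3 equiv), DMSO, rt
Reagents that add atoms: none
Why: IBX oxidises both secondary carbinols without cleaving the 1,2-diol; the 1,2-dione can enolise only towards C1 and is obtained as its enol (diosphenol) form, the tertiary 15-hydroxyl being inert.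

Step 17
Reactants: 23 diosphenol
Product: 24 (4E,6S,9S,15S)-enol triflate: as 23 with 2-OSO2CF3
Conditions: PhNTf2, Et3N, DMAP (cat.), CH2Cl2, 0 °C → rt
Reagents that add atoms: N-phenylbis(trifluoromethanesulfonimide) O=S(=O)(N(c1ccccc1)S(=O)(=O)C(F)(F)F)C(F)(F)F
Why: Only the acidic enol hydroxyl is sulfonylated by the mild triflyl donor under amine base; the hindered tertiary alcohol does not react.

Step 18
Reactants: 24 enol triflate
Product: 25 (4E,6S,9S,15S)-bromo dienone: ring A = 15-hydroxy-2-methylcyclopent-1-en-3-one with exocyclic C4=C5 to the oxolane, isopropenyl ketone on C15, C11H2Br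
Conditions: Me4Sn, Pd2(dba)3 (5 mol %), AsPh3, LiCl, NMP, 45 °C
Reagents that add atoms: tetramethylstannane C[Sn](C)(C)C
Why: Stille coupling: oxidative addition of the electron-poor enol triflate, methyl transfer from tin and reductive elimination give the 2-methyl enone. The neopentyl bromide does not add oxidatively and the enones are spectators under these neutral conditions.

Step 19
Reactants: 25 bromo dienone
Product: 26 (4E,6S,9S,13R,15S)-15-O-deacetyl target: macrocyclic hydroxy dienone with C11–C12 closed and C13H(CH3)
Conditions: Bu3SnH (1.3 equiv, syringe pump, 10 h), AIBN, benzene, 80 °C, 1 mM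
Reagents that add atoms: none
Why: The stannyl radical abstracts bromine from neopentyl C11, and the nucleophilic primary radical adds to the unsubstituted terminus C12 of the isopropenyl ketone in a 12-endo-trig Giese macrocyclisation under high dilution. The trans-oxolane keeps C11 away from C5, so C12 is the only reachable acceptor. The C13 α-keto radical then takes hydrogen from Bu3SnH on the outer face of the new ring, which should favour the 13R epimer with the methyl group on the ring periphery; slow addition keeps the hydride concentration low enough for closure to win over direct reduction.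

Step 20
Reactants: 26 15-O-deacetyl target
Product: 27 CNP0144863.1, the (4E,6S,9S,13R,15S)-15-acetate of 26
Conditions: Ac2O, DMAP, Et3N, CH2Cl2, rt
Reagents that add atoms: acetic anhydride CC(=O)OC(C)=O
Why: DMAP-catalysed acylation of the tertiary α-ketol through the N-acetylpyridinium ion; no β-elimination is possible because both ring neighbours of C15 are trigonal, and the mild amine base should not epimerise C13.

## Compound list

1 | (−)-quinic acid | O[C@@]1(C(=O)O)C[C@@H](O)[C@@H](O)[C@H](O)C1 | starting material
2 | methyl 4,5-O-[(2S,3S)-2,3-dimethoxybutane-2,3-diyl]quinate | O[C@@]1(C(=O)OC)C[C@@H](O)[C@H]2O[C@](C)(OC)[C@@](C)(OC)O[C@@H]2C1 | intermediate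
3 | methyl 3-O-(tert-butyldimethylsilyl)-4,5-O-[(2S,3S)-2,3-dimethoxybutane-2,3-diyl]quinate | O[C@@]1(C(=O)OC)C[C@@H](O[Si](C)(C)C(C)(C)C)[C@H]2O[C@](C)(OC)[C@@](C)(OC)O[C@@H]2C1 | intermediate
4 | N-methoxy-N-methyl-3-O-(tert-butyldimethylsilyl)-4,5-O-[(2S,3S)-2,3-dimethoxybutane-2,3-diyl]quinamide | O[C@@]1(C(=O)N(C)OC)C[C@@H](O[Si](C)(C)C(C)(C)C)[C@H]2O[C@](C)(OC)[C@@](C)(OC)O[C@@H]2C1 | intermediate
5 | N-methoxy-N-methyl-3-O-(tert-butyldimethylsilyl)quinamide (free trans-4,5-diol) | O[C@@]1(C(=O)N(C)OC)C[C@@H](O[Si](C)(C)C(C)(C)C)[C@@H](O)[C@H](O)C1 | intermediate (key-step precursor)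
6 | (2S)-2-hydroxy-N-methoxy-N-methyl-4-oxo-2-[(2R)-2-(tert-butyldimethylsilyloxy)-3-oxopropyl]butanamide | O[C@@](CC=O)(C(=O)N(C)OC)C[C@@H](O[Si](C)(C)C(C)(C)C)C=O | intermediate (not isolated)
7 | (2R,15S)-2-(tert-butyldimethylsilyloxy)-3,15-dihydroxy-4-formyl-N-methoxy-N-methylcyclopentane-15-carboxamide (target numbering, C3/C4 epimers) | O[C@@]1(C(=O)N(C)OC)C[C@@H](O[Si](C)(C)C(C)(C)C)C(O)C1C=O | intermediate (key-step product)
8 | (2R,15S)-2-(tert-butyldimethylsilyloxy)-15-hydroxy-4-[(Z)-hydroxymethylene]-N-methoxy-N-methyl-3-oxocyclopentane-15-carboxamide | O[C@@]1(C(=O)N(C)OC)C[C@@H](O[Si](C)(C)C(C)(C)C)C(=O)/C1=C\O | intermediate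
9 | (2R,15S)-2-(tert-butyldimethylsilyloxy)-15-hydroxy-4-[(E)-iodomethylene]-N-methoxy-N-methyl-3-oxocyclopentane-15-carboxamide | O[C@@]1(C(=O)N(C)OC)C[C@@H](O[Si](C)(C)C(C)(C)C)C(=O)/C1=C/I | intermediate
10 | 3-bromo-2,2-dimethylpropanoic acid | OC(=O)C(C)(C)CBr | starting material
11 | 4-bromo-2-methylbut-1-ene | C=C(C)CCBr | starting material
12 | 3-bromo-2,2-dimethylpropanoyl chloride | ClC(=O)C(C)(C)CBr | intermediate (not isolated)
13 | (3-methylbut-3-en-1-yl)magnesium bromide | C=C(C)CC[Mg]Br | intermediate (not isolated)
14 | 1-bromo-2,2,6-trimethylhept-6-en-3-one | C=C(C)CCC(=O)C(C)(C)CBr | intermediate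
15 | (3S)-1-bromo-2,2,6-trimethylhept-6-en-3-ol | C=C(C)CC[C@H](O)C(C)(C)CBr | intermediate
16 | (3S)-1-bromo-2,2-dimethyl-5-(2-methyloxiran-2-yl)pentan-3-ol (epoxide epimers) | CC1(CC[C@H](O)C(C)(C)CBr)CO1 | intermediate (not isolated)
17 | [(5S)-5-(1-bromo-2-methylpropan-2-yl)-2-methyloxolan-2-yl]methanol (C2 epimers) | OCC1(C)CC[C@H](O1)C(C)(C)CBr | intermediate
18 | (5S)-5-(1-bromo-2-methylpropan-2-yl)-2-methyloxolane-2-carboxylic acid (C2 epimers) | OC(=O)C1(C)CC[C@H](O1)C(C)(C)CBr | intermediate
19 | (2R,4E,6S,9S,15S)-coupled enone (amide, 15-OH, 2-OTBS, C3 ketone, C4=C5–C6 oxolane, C11 bromide) | O[C@@]1(C(=O)N(C)OC)C[C@@H](O[Si](C)(C)C(C)(C)C)C(=O)/C1=C/[C@]1(C)CC[C@H](O1)C(C)(C)CBr | intermediate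
20 | (2R,4Z,6S,9S,15S)-allylic alcohol (C3 carbinol, C3 epimers) | O[C@@]1(C(=O)N(C)OC)C[C@@H](O[Si](C)(C)C(C)(C)C)C(O)/C1=C/[C@]1(C)CC[C@H](O1)C(C)(C)CBr | intermediate
21 | (2R,4Z,6S,9S,15S)-isopropenyl ketone (C14 enone, 2-OTBS, 3-OH) | O[C@@]1(C(=O)C(C)=C)C[C@@H](O[Si](C)(C)C(C)(C)C)C(O)/C1=C/[C@]1(C)CC[C@H](O1)C(C)(C)CBr | intermediate
22 | (2R,4Z,6S,9S,15S)-triol (2-OH, 3-OH, 15-OH, C14 enone) | O[C@@]1(C(=O)C(C)=C)C[C@@H](O)C(O)/C1=C/[C@]1(C)CC[C@H](O1)C(C)(C)CBr | intermediate
23 | (4E,6S,9S,15S)-diosphenol (2,15-dihydroxycyclopent-1-en-3-one ring A) | O[C@@]1(C(=O)C(C)=C)C=C(O)C(=O)/C1=C/[C@]1(C)CC[C@H](O1)C(C)(C)CBr | intermediate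
24 | (4E,6S,9S,15S)-enol triflate (2-OSO2CF3) | O[C@@]1(C(=O)C(C)=C)C=C(OS(=O)(=O)C(F)(F)F)C(=O)/C1=C/[C@]1(C)CC[C@H](O1)C(C)(C)CBr | intermediate
25 | (4E,6S,9S,15S)-bromo dienone (2-methyl ring A, C14 isopropenyl ketone, C11 bromide) | O[C@@]1(C(=O)C(C)=C)C=C(C)C(=O)/C1=C/[C@]1(C)CC[C@H](O1)C(C)(C)CBr | intermediate
26 | (4E,6S,9S,13R,15S)-15-O-deacetyl target (macrocyclic hydroxy dienone) | O[C@@]12C=C(C)C(=O)/C1=C/[C@]1(C)CC[C@H](O1)C(C)(C)CC[C@@H](C)C2=O | intermediate
27 | CNP0144863.1, (4E,6S,9S,13R,15S)-15-acetate | CC(=O)O[C@@]12C=C(C)C(=O)/C1=C/[C@]1(C)CC[C@H](O1)C(C)(C)CC[C@@H](C)C2=O | target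

## Step count and least certain steps

Total: 20 steps. Longest linear sequence: 16 steps from 1 (steps 1–7 and 12–20). The oxolane acid 18 takes steps 8–11 from 10 and 11.

Step 5 (key step). Most likely failure: loss of water from the aldol through the enamine/iminium manifold (β-elimination of the new C3 hydroxyl), and to a lesser degree closure with the reverse donor/acceptor pairing. Fallback, from 6 back to 7: accept the condensation on purpose (pyrrolidine, AcOH) to the cyclopentene carbaldehyde F1. Then carry out copper-catalysed conjugate borylation (B2pin2, CuCl, NaOtBu, DPEphos, MeOH, THF) to the 3-boryl aldehyde F2, and oxidise the C–B bond with NaBO3·4H2O, which returns aldol 7 without relying on the aldol equilibrium.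

Step 12. Most likely failure: consumption of the β-iodo enone by polar addition–elimination of the carboxylate before it is oxidised, together with incomplete control of the face of attack at C6 and of the C4=C5 geometry. A Z isomer cannot be used later, because only the E alkene can close the ring in step 19; if needed it would be re-equilibrated by sensitised irradiation. Fallback, from 18 back to 19: convert 18 (N-hydroxyphthalimide, DIC, DMAP) into the redox-active ester F3 and generate the same C6 radical reductively (Ru(bpy)3(PF6)2, Hantzsch ester, blue LEDs, CH2Cl2) in the presence of 9. No free carboxylate is present, and this mode is established for hindered tertiary radicals.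

Step 19. Most likely failure: reduction of the C11 radical before the slow medium-ring closure, and hydrogen transfer to the wrong face of the C13 radical. Fallback, from 25 back to 26: carry the cyclisation through whatever the C13 ratio, isolate the 13-epimer F4, and equilibrate it through the C13–C14 enol (DBU, toluene, rt). This replaces kinetic hydrogen transfer by thermodynamic control at the only epimerisable centre and recycles F4 to 26; it succeeds only if the natural configuration is the more stable one in the bicycle.

Step 7. Most likely failure: delivery of iodide to the ketone carbon C3 instead of C5, and hydrolytic loss of the β-iodo enone on purification. Fallback, from 8 back to 19: condense 8 with thiophenol (TsOH cat., benzene) to the phenylthiomethylene ketone F5 and oxidise (mCPBA) to the phenylsulfonylmethylene ketone F6. F6 reacts with 18 under the conditions of step 12 by radical addition and loss of sulfinate (the established vinyl sulfone mode) to give 19.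

Step 20. Most likely failure: sluggish acylation of the hindered tertiary hydroxyl, so that forcing conditions bring on epimerisation at C13 or α-ketol rearrangement. Fallback, from 25 to 27: acetylate before ring closure (Ac2O, DMAP, Et3N) to the acetate F7, where no C13 centre exists yet, and run the radical macrocyclisation of step 19 on F7, which gives 27 directly.

## Further compounds

F1 | step 5 | (2R,15S)-2-(tert-butyldimethylsilyloxy)-4-formyl-15-hydroxy-N-methoxy-N-methylcyclopent-3-ene-15-carboxamide | O[C@@]1(C(=O)N(C)OC)C[C@@H](O[Si](C)(C)C(C)(C)C)C=C1C=O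
F2 | step 5 | (2R,15S)-2-(tert-butyldimethylsilyloxy)-4-formyl-15-hydroxy-N-methoxy-N-methyl-3-(4,4,5,5-tetramethyl-1,3,2-dioxaborolan-2-yl)cyclopentane-15-carboxamide | O[C@@]1(C(=O)N(C)OC)C[C@@H](O[Si](C)(C)C(C)(C)C)C(B2OC(C)(C)C(C)(C)O2)C1C=O
F3 | step 12 | 1,3-dioxoisoindolin-2-yl (5S)-5-(1-bromo-2-methylpropan-2-yl)-2-methyloxolane-2-carboxylate | O=C(ON1C(=O)c2ccccc2C1=O)C1(C)CC[C@H](O1)C(C)(C)CBr
F4 | step 19 | 13-epimer of 26 (4E,6S,9S,13S,15S) | O[C@@]12C=C(C)C(=O)/C1=C/[C@]1(C)CC[C@H](O1)C(C)(C)CC[C@H](C)C2=O
F5 | step 7 | (2R,15S)-2-(tert-butyldimethylsilyloxy)-15-hydroxy-N-methoxy-N-methyl-3-oxo-4-[(phenylsulfanyl)methylene]cyclopentane-15-carboxamide | O[C@@]1(C(=O)N(C)OC)C[C@@H](O[Si](C)(C)C(C)(C)C)C(=O)/C1=C/Sc1ccccc1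
F6 | step 7 | (2R,15S)-2-(tert-butyldimethylsilyloxy)-15-hydroxy-N-methoxy-N-methyl-3-oxo-4-[(phenylsulfonyl)methylene]cyclopentane-15-carboxamide | O[C@@]1(C(=O)N(C)OC)C[C@@H](O[Si](C)(C)C(C)(C)C)C(=O)/C1=C/S(=O)(=O)c1ccccc1
F7 | step 20 | 15-O-acetate of 25 | CC(=O)O[C@@]1(C(=O)C(C)=C)C=C(C)C(=O)/C1=C/[C@]1(C)CC[C@H](O1)C(C)(C)CBr
A1 | alternative 1 | macrocyclic acylfulvene (ring double bonds C15=C1 and C2=C3, exocyclic C4=C5, C14 ketone on C15; 6S,9S,13R) | C12=CC(C)=C/C1=C/[C@]1(C)CC[C@H](O1)C(C)(C)CC[C@@H](C)C2=O
A2 | alternative 1 | 15,3-endoperoxide of A1 (2,3-dioxabicyclo[2.2.1]hept-5-ene core) | O3[C@@]12C=C(C)[C@@H](O3)/C1=C/[C@]1(C)CC[C@H](O1)C(C)(C)CC[C@@H](C)C2=O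
A3 | alternative 1 | 15-O-deacetyl target (same structure as 26) | O[C@@]12C=C(C)C(=O)/C1=C/[C@]1(C)CC[C@H](O1)C(C)(C)CC[C@@H](C)C2=O
A4 | alternative 2 | tert-butyl(furan-2-ylmethoxy)dimethylsilane | CC(C)(C)[Si](C)(C)OCc1ccco1
A5 | alternative 2 | 1,3-dibromo-3-methylbutan-2-one | CC(C)(Br)C(=O)CBr
A6 | alternative 2 | 1-[(tert-butyldimethylsilyloxy)methyl]-4,4-dimethyl-8-oxabicyclo[3.2.1]oct-6-en-3-one (enantiomer shown) | CC(C)(C)[Si](C)(C)OC[C@]12C=C[C@H](O1)C(C)(C)C(=O)C2
A7 | alternative 3 | [11](2,5)furanophane with C4 carbinol, 2-methylfuran core, (6S,9S)-oxolane, 13R methyl and C14 silyl ether | OC1C[C@]2(C)CC[C@H](O2)C(C)(C)CC[C@@H](C)C(O[Si](C)(C)C(C)(C)C)c2cc(C)c1o2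
A8 | alternative 3 | ring-contracted 15-hydroxycyclopentenone with saturated C4–C5 and C14 silyl ether | O[C@@]12C=C(C)C(=O)C1C[C@]1(C)CC[C@H](O1)C(C)(C)CC[C@@H](C)C2O[Si](C)(C)C(C)(C)C
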